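**Plan**

1. Retrosynthesis: the two phenol acetates are removed first, then ring C is cut at C2–C3 (carbene C–H insertion). This leaves a diazoketone (C3, C4) on C4a and a benzyl ether on O1; C3–C4 is cut to an aroyl chloride and diazomethane.
2. Ring A is then taken apart: C4–C4a (formylation) and the C8–prenyl bond (allylation) by two ortho-metalations of a symmetric arene, O1–C2 to benzyl bromide, and C8a–O1 to borylation–oxidation of 2-methoxyresorcinol.
3. Enabling feature: C2 is a benzylic carbon bonded to O1. In the O1 benzyl ether its CH2 is therefore a doubly activated C–H site lying 1,6 to a carbene at C3, and joining C2 to C3 closes the six-membered ring C.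
4. Forward order: ring A is fully substituted first (O1, then prenyl at C8, then C4 as CHO, CO2H and COCHN2, with MOM exchanged for acetate). Ring B arrives with the benzyl group, ring C is closed by the insertion, and deacetylation ends the route.
5. Stereochemistry: the single stereocentre C2 (S) comes from the chiral dirhodium carboxylate Rh2(PTTL)4 (divalent rhodium), which selects one of the two enantiotopic benzylic hydrogens; the neutral last step does not touch it.

Key step: step 10

Remark: prenyl = 3-methylbut-2-enyl, MOM = methoxymethyl, Bn = benzyl. Flavanone locants (O1, C2 to C8a) are also used for the corresponding atoms of the open precursors. Rh2(PTTL)4 = dirhodium tetrakis[N-phthaloyl-tert-leucinate].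

Assumption: the route is written for the catalyst antipode that delivers the 2S product. The sense of induction is to be confirmed on a first analytical run.

**Route**

Step 1
Reactants: 1 2-methoxybenzene-1,3-diol (2-methoxyresorcinol)
Product: 2 2-methoxy-1,3-bis(methoxymethoxy)benzene
Conditions: NaH, DMF, 0 °C; MOMCl, 0 °C to rt
Reagents that add atoms: chloromethyl methyl ether, COCCl
Why: Williamson-type O-alkylation of both sodium phenoxides should give the bis-MOM ether, which masks the future O5 and O7 and later directs ortho-metalation.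

Step 2
Reactants: 2 2-methoxy-1,3-bis(methoxymethoxy)benzene
Product: 4 4-methoxy-3,5-bis(methoxymethoxy)phenol, via aryl pinacol boronate 3 (not isolated)
Conditions: [Ir(OMe)(cod)]2 (cat.), 4,4'-di-tert-butyl-2,2'-bipyridine (cat.), B2pin2 (0.6 equiv), THF, 80 °C; then aq. NaOH, H2O2, 0 °C to rt
Reagents that add atoms: hydrogen peroxide, OO; bis(pinacolato)diboron, CC1(C)OB(OC1(C)C)B1OC(C)(C)C(C)(C)O1 (boron group of 3 only)
Why: Iridium-catalysed aromatic C–H borylation is sterically governed and should go to C5, the only ring C–H without an ortho substituent, and alkaline peroxide oxidation of the aryl boronate (aryl shift from boron to oxygen) then gives the phenol whose oxygen becomes O1.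

Step 3
Reactants: 4 4-methoxy-3,5-bis(methoxymethoxy)phenol; 5 benzyl bromide
Product: 6 5-(benzyloxy)-2-methoxy-1,3-bis(methoxymethoxy)benzene
Conditions: K2CO3, DMF, rt
Reagents that add atoms: benzyl bromide (5), BrCc1ccccc1
Why: Williamson ether synthesis on the only free phenol installs the benzyl group whose CH2 becomes C2 and whose phenyl becomes ring B, and the symmetric product has two equivalent ring hydrogens.

Step 4
Reactants: 6 5-(benzyloxy)-2-methoxy-1,3-bis(methoxymethoxy)benzene; 7 prenyl bromide (1-bromo-3-methylbut-2-ene)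
Product: 9 1-(benzyloxy)-4-methoxy-3,5-bis(methoxymethoxy)-2-(3-methylbut-2-enyl)benzene, via aryllithium 8 (not isolated)
Conditions: n-BuLi (1.05 equiv), THF, −20 to 0 °C; CuI (cat.), prenyl bromide, −78 °C to rt
Reagents that add atoms: prenyl bromide (7), CC(C)=CCBr; n-butyllithium, [Li]CCCC (lithium of 8 only)
Why: Directed ortho-metalation should remove one of the two equivalent ring hydrogens, each flanked by a chelating OMOM and the OBn group, and copper-catalysed allylic substitution of the aryllithium at the primary carbon of prenyl bromide then places the prenyl group on the future C8.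

Step 5
Reactants: 9 1-(benzyloxy)-4-methoxy-3,5-bis(methoxymethoxy)-2-(3-methylbut-2-enyl)benzene
Product: 12 2-(benzyloxy)-5-methoxy-4,6-bis(methoxymethoxy)-3-(3-methylbut-2-enyl)benzaldehyde, via aryllithium 10 (not isolated), via lithium aminoalkoxide 11 (not isolated)
Conditions: n-BuLi, THF, −20 to 0 °C; DMF, −78 to 0 °C; H2O
Reagents that add atoms: N,N-dimethylformamide, CN(C)C=O; n-butyllithium, [Li]CCCC (lithium of 10 and 11 only)
Why: A second directed ortho-metalation at the last ring hydrogen (again between OMOM and OBn) followed by formylation with DMF (Bouveault aldehyde synthesis) puts the future C4 on C4a, the ring lithiation between two ether oxygens being expected to outpace benzylic deprotonation at low temperature.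

Step 6
Reactants: 12 2-(benzyloxy)-5-methoxy-4,6-bis(methoxymethoxy)-3-(3-methylbut-2-enyl)benzaldehyde
Product: 13 2-(benzyloxy)-4,6-dihydroxy-5-methoxy-3-(3-methylbut-2-enyl)benzaldehyde
Conditions: HCl (3 M aq.), MeOH, rt to 40 °C
Reagents that add atoms: none
Why: Acid-catalysed acetal exchange with methanol should cleave both MOM ethers while the benzyl ether and the aldehyde persist, dilute acid near room temperature being a standard treatment for MOM ethers of ortho-prenylphenols.

Step 7
Reactants: 13 2-(benzyloxy)-4,6-dihydroxy-5-methoxy-3-(3-methylbut-2-enyl)benzaldehyde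
Product: 14 4,6-diacetoxy-2-(benzyloxy)-5-methoxy-3-(3-methylbut-2-enyl)benzaldehyde
Conditions: Ac2O, pyridine, DMAP (cat.), CH2Cl2, 0 °C to rt
Reagents that add atoms: acetic anhydride, CC(=O)OC(C)=O
Why: DMAP-catalysed O-acylation should esterify both phenols, including the hydrogen-bonded one, giving acetates that have no activated C–H bond and a poorly nucleophilic oxygen for the carbene step.

Step 8
Reactants: 14 4,6-diacetoxy-2-(benzyloxy)-5-methoxy-3-(3-methylbut-2-enyl)benzaldehyde
Product: 15 4,6-diacetoxy-2-(benzyloxy)-5-methoxy-3-(3-methylbut-2-enyl)benzoic acid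
Conditions: NaClO2, NaH2PO4, 2-methyl-2-butene (large excess), t-BuOH–H2O, 0 °C to rt
Reagents that add atoms: sodium chlorite, [Na+].[O-]Cl=O
Why: Pinnick oxidation converts the hindered aldehyde into the acid under buffered conditions that aryl acetates tolerate, the hexasubstituted ring offers no site for chlorination, and the excess 2-methyl-2-butene should intercept HOCl before it reaches the prenyl double bond.

Step 9
Reactants: 15 4,6-diacetoxy-2-(benzyloxy)-5-methoxy-3-(3-methylbut-2-enyl)benzoic acid
Product: 17 1-[4,6-diacetoxy-2-(benzyloxy)-5-methoxy-3-(3-methylbut-2-enyl)phenyl]-2-diazoethanone, via acid chloride 16 (not isolated)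
Conditions: 1-chloro-N,N,2-trimethylprop-1-en-1-amine, CH2Cl2, 0 °C to rt; then CH2N2 (excess), Et2O, 0 °C
Reagents that add atoms: diazomethane, C=[N+]=[N-]; 1-chloro-N,N,2-trimethylprop-1-en-1-amine, CC(C)=C(Cl)N(C)C (chlorine of 16 only)
Why: The chloroenamine should form the acid chloride without liberating HCl (which could add to the prenyl group), and C-acylation of diazomethane (first stage of the Arndt–Eistert sequence) then gives the terminal diazoketone, excess diazomethane taking up the HCl.

Step 10
Reactants: 17 1-[4,6-diacetoxy-2-(benzyloxy)-5-methoxy-3-(3-methylbut-2-enyl)phenyl]-2-diazoethanone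
Product: 18 (2S)-5,7-diacetoxy-6-methoxy-8-(3-methylbut-2-enyl)-2-phenylchroman-4-one
Conditions: Rh2(PTTL)4 (1 mol%, antipode that gives the 2S ketone), CH2Cl2, 0 °C, slow addition of 17
Reagents that add atoms: none
Why: Loss of N2 from 17 at the dirhodium centre should give an electrophilic carbene at C3, which inserts through a concerted, asynchronous three-centre transition state into one C–H bond of the O1 benzyl CH2 and so forms C2–C3. The closest known reaction type is the dirhodium tetracarboxylate-catalysed intramolecular C–H insertion of ortho-alkoxyaryl diazoketones to chroman-4-ones, including enantioselective versions with chiral carboxylate ligands. Ring C closes as a six-membered ring by 1,6-insertion (C3 to C2 across C4, C4a, C8a and O1). C2 is set by the chiral N-phthaloyl-tert-leucinate ligand sphere, which distinguishes the two enantiotopic benzylic hydrogens, the antipode of the catalyst deciding for 2S. The step needs C–H insertion to outrun attack of the carbene on the lone pair of O1 (oxonium ylide, then benzyl shift to a benzofuranone); the doubly activated benzylic ether C–H, a ring A without any aromatic C–H, acetates on O5 and O7 that offer neither an activated C–H nor a nucleophilic oxygen, and a prenyl group on C8 that cannot be reached from C3 should direct the carbene to the benzyl CH2, while slow addition suppresses carbene dimerisation.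

Step 11
Reactants: 18 (2S)-5,7-diacetoxy-6-methoxy-8-(3-methylbut-2-enyl)-2-phenylchroman-4-one
Product: 19 agrandol, (2S)-5,7-dihydroxy-6-methoxy-8-(3-methylbut-2-enyl)-2-phenylchroman-4-one
Conditions: NH4OAc, MeOH–H2O, rt
Reagents that add atoms: none
Why: Ammonium acetate-mediated solvolysis (transesterification to methanol) should remove both aryl acetates at neutral pH, so that neither base-induced opening of ring C to the chalcone (which would racemise C2) nor acid-induced cyclisation of the prenyl group can occur.

**Compound list**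

1 | 2-methoxybenzene-1,3-diol (2-methoxyresorcinol) | COc1c(O)cccc1O | starting material
2 | 2-methoxy-1,3-bis(methoxymethoxy)benzene | COCOc1cccc(OCOC)c1OC | intermediate
3 | 2-[4-methoxy-3,5-bis(methoxymethoxy)phenyl]-4,4,5,5-tetramethyl-1,3,2-dioxaborolane | COCOc1cc(B2OC(C)(C)C(C)(C)O2)cc(OCOC)c1OC | intermediate (not isolated)
4 | 4-methoxy-3,5-bis(methoxymethoxy)phenol | COCOc1cc(O)cc(OCOC)c1OC | intermediate
5 | benzyl bromide | BrCc1ccccc1 | starting material
6 | 5-(benzyloxy)-2-methoxy-1,3-bis(methoxymethoxy)benzene | COCOc1cc(OCc2ccccc2)cc(OCOC)c1OC | intermediate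
7 | prenyl bromide (1-bromo-3-methylbut-2-ene) | CC(C)=CCBr | starting material
8 | [6-(benzyloxy)-3-methoxy-2,4-bis(methoxymethoxy)phenyl]lithium | [Li]c1c(OCOC)c(OC)c(OCOC)cc1OCc1ccccc1 | intermediate (not isolated)
9 | 1-(benzyloxy)-4-methoxy-3,5-bis(methoxymethoxy)-2-(3-methylbut-2-enyl)benzene | COCOc1cc(OCc2ccccc2)c(CC=C(C)C)c(OCOC)c1OC | intermediate
10 | [2-(benzyloxy)-5-methoxy-4,6-bis(methoxymethoxy)-3-(3-methylbut-2-enyl)phenyl]lithium | [Li]c1c(OCOC)c(OC)c(OCOC)c(CC=C(C)C)c1OCc1ccccc1 | intermediate (not isolated)
11 | lithium [2-(benzyloxy)-5-methoxy-4,6-bis(methoxymethoxy)-3-(3-methylbut-2-enyl)phenyl](dimethylamino)methanolate | [Li]OC(N(C)C)c1c(OCOC)c(OC)c(OCOC)c(CC=C(C)C)c1OCc1ccccc1 | intermediate (not isolated)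
12 | 2-(benzyloxy)-5-methoxy-4,6-bis(methoxymethoxy)-3-(3-methylbut-2-enyl)benzaldehyde | O=Cc1c(OCOC)c(OC)c(OCOC)c(CC=C(C)C)c1OCc1ccccc1 | intermediate
13 | 2-(benzyloxy)-4,6-dihydroxy-5-methoxy-3-(3-methylbut-2-enyl)benzaldehyde | O=Cc1c(O)c(OC)c(O)c(CC=C(C)C)c1OCc1ccccc1 | intermediate
14 | 4,6-diacetoxy-2-(benzyloxy)-5-methoxy-3-(3-methylbut-2-enyl)benzaldehyde | O=Cc1c(OC(C)=O)c(OC)c(OC(C)=O)c(CC=C(C)C)c1OCc1ccccc1 | intermediate
15 | 4,6-diacetoxy-2-(benzyloxy)-5-methoxy-3-(3-methylbut-2-enyl)benzoic acid | OC(=O)c1c(OC(C)=O)c(OC)c(OC(C)=O)c(CC=C(C)C)c1OCc1ccccc1 | intermediate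
16 | 4,6-diacetoxy-2-(benzyloxy)-5-methoxy-3-(3-methylbut-2-enyl)benzoyl chloride | ClC(=O)c1c(OC(C)=O)c(OC)c(OC(C)=O)c(CC=C(C)C)c1OCc1ccccc1 | intermediate (not isolated)
17 | 1-[4,6-diacetoxy-2-(benzyloxy)-5-methoxy-3-(3-methylbut-2-enyl)phenyl]-2-diazoethanone | [N-]=[N+]=CC(=O)c1c(OC(C)=O)c(OC)c(OC(C)=O)c(CC=C(C)C)c1OCc1ccccc1 | intermediate
18 | (2S)-5,7-diacetoxy-6-methoxy-8-(3-methylbut-2-enyl)-2-phenylchroman-4-one | COc1c(OC(C)=O)c(CC=C(C)C)c2c(c1OC(C)=O)C(=O)C[C@@H](c1ccccc1)O2 | intermediate
19 | agrandol, (2S)-5,7-dihydroxy-6-methoxy-8-(3-methylbut-2-enyl)-2-phenylchroman-4-one | COc1c(O)c(CC=C(C)C)c2c(c1O)C(=O)C[C@@H](c1ccccc1)O2 | target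

Total step count: 11.
Longest linear sequence: 11 steps (1 to 19); benzyl bromide 5 and prenyl bromide 7 are bought.

**Steps most likely to fail**

Step 10. The carbene may attack the lone pair of O1 (oxonium ylide, then benzyl shift) instead of the benzylic C–H bond, or the catalyst may discriminate the two enantiotopic hydrogens poorly. The fallback separates ring closure from stereocontrol. It sets out from 17, which is cyclised with the achiral Rh2(OAc)4 (divalent rhodium; CH2Cl2, rt), a catalyst chosen only for chemoselectivity, to give racemic 5,7-diacetoxy-6-methoxy-8-(3-methylbut-2-enyl)-2-phenylchroman-4-one F1. A kinetic resolution by asymmetric transfer hydrogenation follows: Cp*RhCl[(R,R)-TsDPEN] (trivalent rhodium), HCO2H/Et3N, EtOAc, rt, stopped near half conversion. By the usual model this antipode should reduce the 2R ketone to (2R,4R)-5,7-diacetoxy-6-methoxy-8-(3-methylbut-2-enyl)-2-phenylchroman-4-ol F2 and leave the 2S ketone. After chromatographic separation the unreduced ketone is 18, where the route is rejoined.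

Step 5. n-BuLi may remove a benzylic hydrogen (the ArCH2 of the prenyl group, or the OCH2Ph, which would lead on to Wittig rearrangement) in competition with the ring hydrogen. The fallback avoids a second organolithium and sets out from 9. Cleavage of the MOM ethers (HCl, MeOH, rt) should give 5-(benzyloxy)-2-methoxy-4-(3-methylbut-2-enyl)benzene-1,3-diol F3. Its only free ring position is ortho to a phenol, so magnesium-mediated ortho-formylation (MgCl2, Et3N, paraformaldehyde, MeCN, reflux; Casnati–Skattebøl) should place the formyl group there and give 13, where the route is rejoined.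

Step 6. During MOM cleavage the acid may promote addition of the neighbouring O7 phenol, or of methanol, across the prenyl double bond (chroman formation). The fallback brings in the prenyl group only after the acid step and sets out from 6. Lithiation of 6 to 8 (n-BuLi, THF) and addition to DMF should give, through the lithium aminoalkoxide lithium [2-(benzyloxy)-5-methoxy-4,6-bis(methoxymethoxy)phenyl](dimethylamino)methanolate F4, the aldehyde 2-(benzyloxy)-5-methoxy-4,6-bis(methoxymethoxy)benzaldehyde F5. HCl in MeOH then gives 2-(benzyloxy)-4,6-dihydroxy-5-methoxybenzaldehyde F6. Its non-chelated 4-hydroxyl is O-alkylated with methyl 2-methylbut-3-en-2-yl carbonate under Pd(PPh3)4 catalysis (zerovalent palladium, THF, rt; Tsuji–Trost etherification) to 2-(benzyloxy)-6-hydroxy-5-methoxy-4-[(2-methylbut-3-en-2-yl)oxy]benzaldehyde F7. Aromatic Claisen rearrangement (toluene, 110 °C) should move the allyl unit to the only free ortho carbon as a prenyl group and give 13, where the route is rejoined. This path also avoids lithiation in the presence of the prenyl group.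

**Further compounds**

F1 | step 10 | racemic 5,7-diacetoxy-6-methoxy-8-(3-methylbut-2-enyl)-2-phenylchroman-4-one | COc1c(OC(C)=O)c(CC=C(C)C)c2c(c1OC(C)=O)C(=O)CC(c1ccccc1)O2
F2 | step 10 | (2R,4R)-5,7-diacetoxy-6-methoxy-8-(3-methylbut-2-enyl)-2-phenylchroman-4-ol | COc1c(OC(C)=O)c(CC=C(C)C)c2c(c1OC(C)=O)[C@H](O)C[C@H](c1ccccc1)O2
F3 | step 5 | 5-(benzyloxy)-2-methoxy-4-(3-methylbut-2-enyl)benzene-1,3-diol | COc1c(O)cc(OCc2ccccc2)c(CC=C(C)C)c1O
F4 | step 6 | lithium [2-(benzyloxy)-5-methoxy-4,6-bis(methoxymethoxy)phenyl](dimethylamino)methanolate | [Li]OC(N(C)C)c1c(OCOC)c(OC)c(OCOC)cc1OCc1ccccc1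
F5 | step 6 | 2-(benzyloxy)-5-methoxy-4,6-bis(methoxymethoxy)benzaldehyde | O=Cc1c(OCOC)c(OC)c(OCOC)cc1OCc1ccccc1
F6 | step 6 | 2-(benzyloxy)-4,6-dihydroxy-5-methoxybenzaldehyde | O=Cc1c(O)c(OC)c(O)cc1OCc1ccccc1
F7 | step 6 | 2-(benzyloxy)-6-hydroxy-5-methoxy-4-[(2-methylbut-3-en-2-yl)oxy]benzaldehyde | O=Cc1c(O)c(OC)c(OC(C)(C)C=C)cc1OCc1ccccc1
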